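## Structural features

- The target is a germacranolide. Numbering used throughout, also for intermediates: ring carbons C1–C10; C1 bears the free OH, C3 the acetate, C8 the (2R)-2-methylbutanoate; C14 is the methyl on C10 and C15 the methyl on C4; the α-methylene-γ-butyrolactone is O–C6, C7–C11(=C13)–C12(=O).
- Read from the SMILES, the target is 1S,3S,6S,7R,8R with 4Z,9Z olefins, a cis-fused lactone (H6 and H7 cis) and a 2′R acyl side chain.
- The ten-membered carbocycle is a (Z,Z)-cyclodeca-1,6-diene. It consists of two Z-2-methylbut-2-ene-1,4-dioxy units (O6–C6–C5=C4–C3–O3 and O8–C8–C9=C10–C1–O1) joined by the C2 methylene and by C7.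
- C6–C7–C8 is a contiguous triad of ribo type: O6 and O8 are related like the two ends of a meso triad and differ only in being lactone and ester oxygen. C1/C3 is an anti-1,3-diol that is acetylated only at O3.
- Fragile groups: the α-methylene lactone (Michael acceptor), four allylic C–O bonds, esters that can migrate between neighbouring oxygens, and Z-γ-oxy enals and enones that isomerise or cyclise to furans when a neighbouring hydroxyl is free.
- The real difficulty is closing the ten-membered ring while four allylic oxygens end up in four different states (lactone, acetate, 2-methylbutanoate, free OH) and C1/C3 are set relative to the triad.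
- The key step exploits the C1–C2–C3 anti-1,3-diol monoacetate lying between the two Z-olefins. It is the retron of an aldol bond C2–C3 followed by an Evans–Tishchenko reduction, and allylic strain across C4=C5 relays the configuration of C6 to C3.

## Logic of the disconnections

In one sentence: a samarium(II)-mediated intramolecular Reformatsky reaction of 23, whose C2 enolate adds to its own C3 aldehyde, closes the ten-membered ring.

- **26 ⇒ 25.** The O3–acetyl bond and the C1–H bond are cut together. An anti-1,3-diol monoester is what an Evans–Tishchenko reduction of a β-hydroxy ketone with acetaldehyde delivers. This removes the C1 stereocentre and the O1/O3 differentiation in one operation. The forward step needs a free C3–OH, a C1 ketone and intramolecular hydride delivery.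
- **25 ⇒ 23.** The C2–C3 bond is cut, which opens the carbocycle between the two Z-olefins. The precursor 23 is an open chain on a lactone core with a C3 aldehyde on the C6 arm and a C1 bromomethyl ketone on the C8 arm. The forward step must generate the enolate 24 selectively, close a ten-membered ring and choose one face of the C3 aldehyde.
- **23 ⇒ 20 (through 22 and 21).** Only the arm termini change: the C3 aldehyde comes from a primary allylic alcohol, and the C1–C2 bromomethyl ketone from a C10 vinyl iodide by coupling with an α-ethoxyvinyl unit and bromination. The sensitive enal and bromo ketone therefore appear only in the last steps before cyclisation.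
- **20 ⇒ 16 (through 19, 18 and 17).** The lactone O6–C12 bond and the silyl ether on O3 are cut. The lactone is closed only after O8 carries its ester, so no free hydroxyl ever sits next to the lactone and translactonisation from O6 to O8 is excluded.
- **16 ⇒ 15.** The C9=C10 bond is cut by a Z-selective iodo-olefination of a lactol. Opening the furanose at this point releases O6 as the only free hydroxyl, so the ring oxygen of the sugar becomes the lactone oxygen.
- **15 ⇒ 12 + 13 (through 14).** The O8–acyl bond is cut. O8 is the hydroxyl next to the anomeric carbon of 12, so it is acylated together with the anomeric oxygen and the anomeric ester is then removed selectively.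
- **12 ⇒ 8 (through 11, 10 and 9).** The C11=C13 methylene and the 1,2-acetonide are removed. Methylenation is placed before any enolisable ester other than the tert-butyl ester is present. The tert-butyl ester is chosen because it does not lactonise onto O8 under the acetal hydrolysis.
- **8 ⇒ 5 (through 7 and 6).** The C4=C5 bond is cut by a Z-selective olefination of a sugar aldehyde, followed by ester reduction and silylation.
- **5 ⇒ 1 (through 4, 3 and 2).** The C7–C11 bond is cut (olefination of a 3-ulose, then hydrogenation from the convex face) and the sugar C5–C6 bond is restored. The triad C6–C7–C8 maps onto C4–C3–C2 of an L-ribo furanose whose ring oxygen is O6. The L series is required because the arm on the lactone carbinol must be the aldehyde arm.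

## Other disconnections considered

**Alternative 1:** Cut C6–C7 and O6–C12. The forward step is an intramolecular Nozaki–Hiyama–Kishi or zinc Barbier allylation of the ω-formyl (Z)-2-(bromomethyl)enoate A1 with lactonisation to A2, the route drawn first for germacranolides.
- The ring closure would have to set C6 and C7 together, cis to each other and correctly relative to C8, in a ten-membered allylmetal transition state. Allylchromium additions normally favour the anti adduct, which leads to the trans-fused lactone.
- A1 must already carry C1, C3 and C8, made one by one with nothing relaying one to the next.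
- The chosen plan takes the triad from a rigid furanose and asks the ring closure for one stereocentre only.

**Alternative 2:** Cut C9=C10. The forward step is ring-closing metathesis of the diene A3 to A2.
- The olefin to be formed is trisubstituted, comes from a 1,1-disubstituted partner and is flanked by two oxygenated allylic centres.
- Metathesis offers no kinetic control of Z geometry in a strained ten-membered ring, and the acrylate is a competing partner.
- All five ring stereocentres would have to be in place beforehand, so the step removes no stereochemical work.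

**Alternative 3:** Cut C1–C2 and O3–N. The forward step is an intramolecular nitrile oxide cycloaddition of the nitrile oxide from oxime A4 to the bridged isoxazoline A5, followed by N–O cleavage to 25.
- It uses the same retron as the chosen plan, but a seven-atom tether leaves the bridged-versus-fused regiochemistry open.
- Facial selectivity on a terminal vinyl group is less constrained than on the s-trans enal.
- N–O cleavage must be done next to a Z-enone and an α-methylene lactone, and the sequence is two steps longer than the aldol closure.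

Key step: step 18

Assumption: 1,2:5,6-di-O-isopropylidene-α-L-glucofuranose (1) is taken as a purchasable sugar derivative; it is otherwise one acetonation step from commercial L-glucose. (R)-2-Methylbutanoic acid (13) is commercial.

## Route

Step 1
Reactants: 1 diacetone-L-glucose
Product: 2 1,2:5,6-di-O-isopropylidene-α-L-ribo-hexofuranos-3-ulose
Conditions: Dess–Martin periodinane, CH2Cl2, rt
Reagents that add atoms: none
Why: Dess–Martin oxidation of the only free hydroxyl gives the 3-ulose; the carbinol carbon that is oxidised is the future C7, so no stereochemical information is lost that is not rebuilt in step 3.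

Step 2
Reactants: 2 L-3-ulose
Product: 3 exocyclic tert-butyl enoate (E/Z mixture)
Conditions: t-BuO2CCH2P(O)(OEt)2, NaH, THF, 0 °C to rt
Reagents that add atoms: tert-butyl 2-(diethoxyphosphoryl)acetate CCOP(=O)(CC(=O)OC(C)(C)C)OCC
Why: Horner–Wadsworth–Emmons olefination of the ketone brings in C11 and C12; the olefin geometry is irrelevant because the double bond is saturated in the next step.

Step 3
Reactants: 3 exocyclic enoate
Product: 4 3-C-(tert-butoxycarbonylmethyl)-3-deoxy-1,2:5,6-di-O-isopropylidene-α-L-allofuranose
Conditions: H2 (1 atm), 10% Pd/C, EtOAc, rt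
Reagents that add atoms: none
Why: Heterogeneous hydrogenation should deliver hydrogen to the convex face of the cis-fused bicycle, anti to the 1,2-acetonide, so the CH2CO2tBu branch ends cis to the oxygen on the future C8; this sets C7.

Step 4
Reactants: 4 allo ester
Product: 5 3-C-(tert-butoxycarbonylmethyl)-3-deoxy-1,2-O-isopropylidene-α-L-ribo-pentodialdo-1,4-furanose
Conditions: H5IO6, EtOAc, rt
Reagents that add atoms: none
Why: Periodic acid hydrolyses the terminal acetonide selectively and cleaves the liberated glycol in the same pot (glycol cleavage), unmasking the C5 aldehyde while the 1,2-acetonide and the tert-butyl ester stay intact.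

Step 5
Reactants: 5 C5 aldehyde
Product: 6 (Z)-C4=C5 methyl enoate
Conditions: (CF3CH2O)2P(O)CH(CH3)CO2CH3, KHMDS, 18-crown-6, THF, −78 °C
Reagents that add atoms: methyl 2-[bis(2,2,2-trifluoroethoxy)phosphoryl]propanoate COC(=O)C(C)P(=O)(OCC(F)(F)F)OCC(F)(F)F
Why: Still–Gennari olefination; the electron-poor phosphonate under dissociating conditions gives the kinetic Z-trisubstituted enoate with α-alkoxy aldehydes, which sets the C4=C5 geometry and brings in C3, C4 and C15.

Step 6
Reactants: 6 Z-enoate
Product: 7 Z-allylic alcohol (C3–OH)
Conditions: DIBAL-H (2.3 equiv), CH2Cl2, −78 °C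
Reagents that add atoms: none
Why: DIBAL-H reduces the conjugated methyl ester to the allylic alcohol at −78 °C, whereas the hindered tert-butyl ester should react much more slowly; the Z geometry is not touched.

Step 7
Reactants: 7 allylic alcohol
Product: 8 3-O-TBDPS ether
Conditions: TBDPSCl, imidazole, CH2Cl2, rt
Reagents that add atoms: tert-butyl(chloro)diphenylsilane CC(C)(C)[Si](Cl)(c1ccccc1)c1ccccc1
Why: Standard silylation of the primary allylic alcohol; TBDPS is chosen because it should survive LDA, warm aqueous acetic acid, acylation, the ylide of step 12 and TMSOTf.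

Step 8
Reactants: 8 silyl ether
Product: 11 tert-butyl acrylate (C11=C13 in place), via Mannich base 9 (not isolated), via ammonium iodide 10 (not isolated)
Conditions: LDA, THF, −78 °C; CH2=NMe2+ I−, −78 to 0 °C; then MeI, THF/MeOH, rt; then DBU, CH2Cl2, rt
Reagents that add atoms: Eschenmoser's salt (N,N-dimethylmethyleneiminium iodide) C=[N+](C)C.[I-]
Why: Ester-enolate Mannich reaction, quaternisation and E1cB elimination (α-methylenation) install C13 while the tert-butyl ester is the only enolisable carbonyl; C7 bears no acidic hydrogen toward this enolate and keeps its configuration.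

Step 9
Reactants: 11 acrylate acetonide
Product: 12 lactol diol (anomeric mixture)
Conditions: AcOH/H2O (4:1), 70 °C
Reagents that add atoms: none
Why: Acid hydrolysis of the 1,2-O-isopropylidene acetal; the tert-butyl ester resists acyl-oxygen exchange, so the cis hydroxyl on C8 should not be captured as a lactone, and TBDPS is stable to aqueous acetic acid.

Step 10
Reactants: 12 lactol diol; 13 (R)-2-methylbutanoic acid
Product: 14 bis[(2R)-2-methylbutanoate] (anomeric mixture)
Conditions: 13 (3 equiv), DIC, DMAP (cat.), CH2Cl2, 0 °C to rt
Reagents that add atoms: none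
Why: Steglich esterification of both hydroxyls removes any need for selectivity between them; with catalytic DMAP at 0 °C the α-stereocentre of the acid should not be enolised.

Step 11
Reactants: 14 bis-ester
Product: 15 lactol carrying the (2R)-2-methylbutanoate on O8
Conditions: Bu3SnOMe, THF, 60 °C; aqueous work-up
Reagents that add atoms: none
Why: Tin-alkoxide transesterification cleaves only the acetal-type anomeric ester (selective anomeric deacylation) and avoids amine nucleophiles that could add to the acrylate; the O8 ester is an ordinary secondary ester and stays.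

Step 12
Reactants: 15 acylated lactol
Product: 16 open-chain (9Z)-10-iodo olefin with free C6–OH
Conditions: Ph3P+CH(I)CH3 I−, NaHMDS, THF/DMPU, −78 °C; add 15; AcOH quench at −78 °C
Reagents that add atoms: (1-iodoethyl)triphenylphosphonium iodide CC(I)[P+](c1ccccc1)(c1ccccc1)c1ccccc1.[I-]
Why: Stork–Zhao olefination of the ring-opened aldehyde tautomer gives the (Z)-2-iodoalkene with iodine cis to C8, which fixes the C9=C10 geometry, brings in C10 and C14 and frees O6 as the only hydroxyl; low temperature and a cold acidic quench are meant to keep the O8 ester from migrating to the O6 alkoxide.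

Step 13
Reactants: 16 hydroxy tert-butyl ester
Product: 19 α-methylene-γ-butyrolactone (3-O-TBDPS; vinyl iodide), via bis-TMS derivative 17 (not isolated), via hydroxy acid 18 (not isolated)
Conditions: TMSOTf, 2,6-lutidine, CH2Cl2, 0 °C; aq. citric acid; then DIC, DMAP (cat.), CH2Cl2, 0 °C
Reagents that add atoms: none
Why: TMSOTf/2,6-lutidine converts the tert-butyl ester into the silyl ester with loss of isobutene and masks O6 against ionisation, mild acid frees the hydroxy acid, and carbodiimide lactonisation closes the five-membered ring at O6; the C6–O bond is never broken, so C6 keeps its configuration and the cis fusion follows from C6/C7.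

Step 14
Reactants: 19 silyl ether lactone
Product: 20 primary allylic alcohol (C3–OH)
Conditions: HF·pyridine, pyridine/THF, 0 °C to rt
Reagents that add atoms: none
Why: Fluoride-mediated desilylation under buffered acidic conditions removes TBDPS without acyl migration and without touching the vinyl iodide or the α-methylene lactone.

Step 15
Reactants: 20 vinyl iodide
Product: 21 2-ethoxy-1,3-diene (masked C1 methyl ketone)
Conditions: CH2=C(OEt)SnBu3, Pd(PPh3)4 (cat.), CuI (cat.), DMF, rt
Reagents that add atoms: tributyl(1-ethoxyvinyl)stannane CCCC[Sn](CCCC)(CCCC)C(=C)OCC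
Why: Stille coupling proceeds with retention of the olefin geometry and brings in C1 and C2; room temperature with copper co-catalysis is chosen so that transmetalation outruns a Heck reaction of the vinylpalladium species with the acrylate.

Step 16
Reactants: 21 enol ether
Product: 22 C1 bromomethyl ketone
Conditions: NBS (1.05 equiv), THF/H2O (4:1), 0 °C
Reagents that add atoms: N-bromosuccinimide O=C1CCC(=O)N1Br; water O
Why: Electrophilic bromination of the enol ether at its terminal carbon and hydrolysis of the oxocarbenium ion give the α-bromo ketone directly; the enol ether is by far the most nucleophilic olefin, so one equivalent of NBS should leave the others alone.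

Step 17
Reactants: 22 allylic alcohol
Product: 23 C3 enal / C1 bromomethyl ketone
Conditions: Dess–Martin periodinane, CH2Cl2, 0 °C
Reagents that add atoms: none
Why: Dess–Martin oxidation converts the primary allylic alcohol into the Z-enal under neutral, cold conditions that should neither isomerise the Z-olefin nor disturb the α-bromo ketone; 23 is used at once.

Step 18
Reactants: 23 seco keto-aldehyde
Product: 25 macrocyclic 3-hydroxy-1-ketone, via samarium enolate 24 (not isolated)
Conditions: SmI2 (2.1 equiv, 0.1 M in THF, added slowly), THF (2 mM in 23), −78 °C; pH 7 buffer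
Reagents that add atoms: none
Why: Two single-electron transfers from SmI2 cleave the C2–Br bond and give the samarium(III) dienolate 24, whose C2 adds to the C3 aldehyde through a samarium-bridged, chair-like aldol transition state (intramolecular samarium Reformatsky reaction). The closest known reaction type is the SmI2-mediated intramolecular Reformatsky cyclisation of α-halo ketones and esters onto aldehydes, which is used to close eight- to fourteen-membered rings. The ten-membered carbocycle C1–C10 closes in a 10-exo-trig mode; eight of its ten atoms already lie in the two rigid Z-allylic units C3–C4=C5–C6 and C8–C9=C10–C1, which should favour ring closure over oligomerisation at high dilution. The only new stereocentre, C3, is controlled by allylic 1,3-strain across the Z C4=C5 bond: H–C6 must lie in the olefin plane facing the formyl group, so O6 and C7 occupy opposite faces, and because the enolate is tethered through C7 it can reach the s-trans enal only from the C7 face, which leads to 3S. Chemoselectivity rests on rate: the α-bromo ketone is reduced far faster than enal, enone or acrylate, and SmI2 is added only as fast as it is consumed so that no excess reductant meets the γ-acyloxy enone of the product. The hard samarium enolate should add 1,2 to the aldehyde in preference to conjugate addition to the enal or the α-methylene lactone, and the samarium aldolate is not basic enough to trigger retro-aldol or acyl migration before the buffered quench.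

Step 19
Reactants: 25 β-hydroxy ketone
Product: 26 CNP0282531.1 (target)
Conditions: SmI2 (0.3 equiv), CH3CHO (8 equiv), THF, −10 °C
Reagents that add atoms: acetaldehyde CC=O
Why: Evans–Tishchenko reduction: the samarium-bound hemiacetal formed from the C3 hydroxyl and acetaldehyde delivers hydride intramolecularly to the C1 ketone through a chair-like bicyclic transition state, which should give the 1,3-anti diol with the acetate on O3 and the free hydroxyl on C1, that is 1S from 3S.

## Compound list

1 | 1,2:5,6-di-O-isopropylidene-α-L-glucofuranose (diacetone-L-glucose) | CC1(C)OC[C@H](O1)[C@@H]1O[C@H]2OC(C)(C)O[C@H]2[C@@H]1O | starting material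
2 | 1,2:5,6-di-O-isopropylidene-α-L-ribo-hexofuranos-3-ulose | CC1(C)OC[C@H](O1)[C@@H]1O[C@H]2OC(C)(C)O[C@H]2C1=O | intermediate
3 | tert-butyl 2-(3-deoxy-1,2:5,6-di-O-isopropylidene-α-L-ribo-hexofuranos-3-ylidene)acetate (E/Z mixture) | CC1(C)OC[C@H](O1)[C@@H]1O[C@H]2OC(C)(C)O[C@H]2C1=CC(=O)OC(C)(C)C | intermediate
4 | 3-C-(tert-butoxycarbonylmethyl)-3-deoxy-1,2:5,6-di-O-isopropylidene-α-L-allofuranose | CC1(C)OC[C@H](O1)[C@@H]1O[C@H]2OC(C)(C)O[C@H]2[C@H]1CC(=O)OC(C)(C)C | intermediate
5 | 3-C-(tert-butoxycarbonylmethyl)-3-deoxy-1,2-O-isopropylidene-α-L-ribo-pentodialdo-1,4-furanose | O=C[C@@H]1O[C@H]2OC(C)(C)O[C@H]2[C@H]1CC(=O)OC(C)(C)C | intermediate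
6 | methyl (5Z)-3-C-(tert-butoxycarbonylmethyl)-3,5,6-trideoxy-1,2-O-isopropylidene-6-C-methyl-α-L-ribo-hept-5-enofuranuronate | COC(=O)/C(C)=C\[C@@H]1O[C@H]2OC(C)(C)O[C@H]2[C@H]1CC(=O)OC(C)(C)C | intermediate
7 | (5Z)-3-C-(tert-butoxycarbonylmethyl)-3,5,6-trideoxy-1,2-O-isopropylidene-6-C-methyl-α-L-ribo-hept-5-enofuranose | OC/C(C)=C\[C@@H]1O[C@H]2OC(C)(C)O[C@H]2[C@H]1CC(=O)OC(C)(C)C | intermediate
8 | 7-O-(tert-butyldiphenylsilyl) ether of 7 | CC(C)(C)[Si](OC/C(C)=C\[C@@H]1O[C@H]2OC(C)(C)O[C@H]2[C@H]1CC(=O)OC(C)(C)C)(c1ccccc1)c1ccccc1 | intermediate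
9 | Mannich base: 8 with CH(CH2NMe2)CO2tBu on the branch (epimers at C11) | CC(C)(C)[Si](OC/C(C)=C\[C@@H]1O[C@H]2OC(C)(C)O[C@H]2[C@H]1C(CN(C)C)C(=O)OC(C)(C)C)(c1ccccc1)c1ccccc1 | intermediate (not isolated)
10 | trimethylammonium iodide of 9 | CC(C)(C)[Si](OC/C(C)=C\[C@@H]1O[C@H]2OC(C)(C)O[C@H]2[C@H]1C(C[N+](C)(C)C)C(=O)OC(C)(C)C)(c1ccccc1)c1ccccc1.[I-] | intermediate (not isolated)
11 | tert-butyl acrylate: 8 with C(=CH2)CO2tBu on the branch carbon | CC(C)(C)[Si](OC/C(C)=C\[C@@H]1O[C@H]2OC(C)(C)O[C@H]2[C@H]1C(=C)C(=O)OC(C)(C)C)(c1ccccc1)c1ccccc1 | intermediate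
12 | free lactol of 11 (1,2-diol, anomeric mixture) | CC(C)(C)[Si](OC/C(C)=C\[C@@H]1OC(O)[C@@H](O)[C@H]1C(=C)C(=O)OC(C)(C)C)(c1ccccc1)c1ccccc1 | intermediate
13 | (R)-2-methylbutanoic acid | CC[C@@H](C)C(=O)O | starting material
14 | 1,2-bis-O-[(2R)-2-methylbutanoyl] derivative of 12 (anomeric mixture) | CC(C)(C)[Si](OC/C(C)=C\[C@@H]1OC(OC(=O)[C@H](C)CC)[C@@H](OC(=O)[C@H](C)CC)[C@H]1C(=C)C(=O)OC(C)(C)C)(c1ccccc1)c1ccccc1 | intermediate
15 | 2-O-[(2R)-2-methylbutanoyl] lactol (ester on the future O8; anomeric mixture) | CC(C)(C)[Si](OC/C(C)=C\[C@@H]1OC(O)[C@@H](OC(=O)[C@H](C)CC)[C@H]1C(=C)C(=O)OC(C)(C)C)(c1ccccc1)c1ccccc1 | intermediate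
16 | open-chain tert-butyl ester: 3-O-TBDPS, (4Z)-olefin, 6-OH, 7-[1-(tert-butoxycarbonyl)ethenyl], 8-O-(2R)-2-methylbutanoyl, (9Z)-10-iodo olefin | CC(C)(C)[Si](OC/C(C)=C\[C@H](O)[C@H](C(=C)C(=O)OC(C)(C)C)[C@H](OC(=O)[C@H](C)CC)/C=C(/C)I)(c1ccccc1)c1ccccc1 | intermediate
17 | 6-O-trimethylsilyl ether trimethylsilyl ester corresponding to 16 | CC(C)(C)[Si](OC/C(C)=C\[C@H](O[Si](C)(C)C)[C@H](C(=C)C(=O)O[Si](C)(C)C)[C@H](OC(=O)[C@H](C)CC)/C=C(/C)I)(c1ccccc1)c1ccccc1 | intermediate (not isolated)
18 | 6-hydroxy acrylic acid corresponding to 16 | CC(C)(C)[Si](OC/C(C)=C\[C@H](O)[C@H](C(=C)C(=O)O)[C@H](OC(=O)[C@H](C)CC)/C=C(/C)I)(c1ccccc1)c1ccccc1 | intermediate (not isolated)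
19 | α-methylene-γ-butyrolactone with (Z)-CH=C(CH3)CH2OTBDPS on C6 and (Z)-CH(O-acyl)CH=C(CH3)I on C7 | C=C1C(=O)O[C@@H](/C=C(/C)CO[Si](c2ccccc2)(c2ccccc2)C(C)(C)C)[C@H]1[C@H](OC(=O)[C@H](C)CC)/C=C(/C)I | intermediate
20 | C3 alcohol of 19 (TBDPS removed) | C=C1C(=O)O[C@@H](/C=C(/C)CO)[C@H]1[C@H](OC(=O)[C@H](C)CC)/C=C(/C)I | intermediate
21 | 2-ethoxy-1,3-diene (iodine of 20 replaced by 1-ethoxyvinyl) | C=C1C(=O)O[C@@H](/C=C(/C)CO)[C@H]1[C@H](OC(=O)[C@H](C)CC)/C=C(/C)C(=C)OCC | intermediate
22 | C1 bromomethyl ketone, C3 alcohol | C=C1C(=O)O[C@@H](/C=C(/C)CO)[C@H]1[C@H](OC(=O)[C@H](C)CC)/C=C(/C)C(=O)CBr | intermediate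
23 | C3 (Z)-enal, C1 bromomethyl (Z)-enone (2,3-seco precursor) | C=C1C(=O)O[C@@H](/C=C(/C)C=O)[C@H]1[C@H](OC(=O)[C@H](C)CC)/C=C(/C)C(=O)CBr | intermediate
24 | samarium(III) dienolate of 23 | C=C1C(=O)O[C@@H](/C=C(/C)C=O)[C@H]1[C@H](OC(=O)[C@H](C)CC)/C=C(/C)C(=C)O[Sm](I)I | intermediate (not isolated)
25 | macrocyclic (3S)-3-hydroxy-1-ketone (target lacking the acetyl group, C1 as ketone) | C=C1C(=O)O[C@H]2/C=C(/C)[C@@H](O)CC(=O)/C(C)=C\[C@@H](OC(=O)[C@H](C)CC)[C@@H]12 | intermediate
26 | CNP0282531.1: (1S,3S,6S,7R,8R,4Z,9Z)-3-acetoxy-1-hydroxy-8-[(2R)-2-methylbutanoyloxy]germacra-4,9,11(13)-trien-12,6-olide | C=C1C(=O)O[C@H]2/C=C(/C)[C@@H](OC(C)=O)C[C@H](O)/C(C)=C\[C@@H](OC(=O)[C@H](C)CC)[C@@H]12 | target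

## Step count and least certain steps

Total step count: 19. Longest linear sequence: 19 steps (1 to 26); 13 enters in step 10.

**Step 18 (key step).**
- What may go wrong: over-reduction if SmI2 accumulates (reductive loss of the γ-acyloxy group from the enone, pinacol coupling of the enal); intermolecular aldol addition; conjugate addition of the enolate to the α-methylene lactone across the ring; poor facial selectivity if a rotamer with O6 in the olefin plane competes with the H-in-plane rotamer.
- Fallback (closes the ring at C1–C10 instead): set out from 20. Dess–Martin oxidation gives the Z-enal vinyl iodide F1. Allylboration with B-allyldiisopinocampheylborane (the antipode that delivers the 3S carbinol, ethanolamine work-up) gives the homoallylic alcohol F2. Acetylation (Ac2O, pyridine) gives the acetate F3. Johnson–Lemieux cleavage of the monosubstituted vinyl group (OsO4 cat., NaIO4, 2,6-lutidine) gives the β-acetoxy aldehyde F4. An intramolecular Nozaki–Hiyama–Kishi reaction of F4 (CrCl2, NiCl2 cat., DMSO/THF, high dilution) joins the vinyl iodide carbon C10 to the C1 aldehyde and returns to the route at 26. The C1 configuration would then rest on substrate control.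

**Step 12.**
- What may go wrong: migration of the 2-methylbutanoyl group from O8 to the O6 alkoxide that the ring opening liberates, which would scramble the roles of O6 and O8; epimerisation at C8 in the transient α-acyloxy aldehyde.
- Fallback (O8 carried as a non-migrating silyl ether, ester installed after the lactone): set out from 12. TESOTf/2,6-lutidine gives the bis-triethylsilyl ether F5. The acetal-type anomeric silyl ether is cleaved selectively (K2CO3, MeOH, 0 °C) to the 2-O-TES lactol F6. Stork–Zhao olefination gives the open-chain vinyl iodide F7. The conditions of step 13 give the lactone F8. PPTS in MeOH removes the secondary TES ether to give the C8 alcohol F9. Steglich esterification with 13 returns to the route at 19.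

**Step 19.**
- What may go wrong: samarium-promoted migration of the acetyl group from O3 to O1 after the reduction; retro-aldol opening of the macrocycle; slow hemiacetal formation at the hindered ring aldolate, so that acetaldehyde self-condensation wins.
- Fallback (external reagent control instead of internal hydride delivery): set out from 25. Acetylation (Ac2O, pyridine, DMAP cat., 0 °C) gives the β-acetoxy enone F10. A Corey–Bakshi–Shibata 1,2-reduction (oxazaborolidine antipode chosen for 1S, catecholborane, toluene, −78 °C) returns to the route at 26.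

**Step 6.**
- What may go wrong: loss of chemoselectivity, with partial reduction of the tert-butyl ester next to the enoate.
- Fallback (no ester reduction): set out from 5. Stork–Zhao olefination gives the (Z)-vinyl iodide F11. Stille coupling with (tributylstannyl)methanol (Pd(PPh3)4, dioxane, 80 °C) returns to the route at 7.

## Further compounds

F1 | step 18 | Z-enal vinyl iodide (20 with CHO at C3) | C=C1C(=O)O[C@@H](/C=C(/C)C=O)[C@H]1[C@H](OC(=O)[C@H](C)CC)/C=C(/C)I
F2 | step 18 | (3S)-homoallylic alcohol from allylation of F1 | C=C1C(=O)O[C@@H](/C=C(/C)[C@@H](O)CC=C)[C@H]1[C@H](OC(=O)[C@H](C)CC)/C=C(/C)I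
F3 | step 18 | 3-O-acetate of F2 | C=C1C(=O)O[C@@H](/C=C(/C)[C@@H](OC(C)=O)CC=C)[C@H]1[C@H](OC(=O)[C@H](C)CC)/C=C(/C)I
F4 | step 18 | β-acetoxy aldehyde (C1 aldehyde, C10 vinyl iodide) | C=C1C(=O)O[C@@H](/C=C(/C)[C@@H](OC(C)=O)CC=O)[C@H]1[C@H](OC(=O)[C@H](C)CC)/C=C(/C)I
F5 | step 12 | 1,2-bis-O-triethylsilyl derivative of 12 | CC(C)(C)[Si](OC/C(C)=C\[C@@H]1OC(O[Si](CC)(CC)CC)[C@@H](O[Si](CC)(CC)CC)[C@H]1C(=C)C(=O)OC(C)(C)C)(c1ccccc1)c1ccccc1
F6 | step 12 | 2-O-triethylsilyl lactol | CC(C)(C)[Si](OC/C(C)=C\[C@@H]1OC(O)[C@@H](O[Si](CC)(CC)CC)[C@H]1C(=C)C(=O)OC(C)(C)C)(c1ccccc1)c1ccccc1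
F7 | step 12 | open-chain (9Z)-10-iodo olefin with 8-O-TES and free 6-OH | CC(C)(C)[Si](OC/C(C)=C\[C@H](O)[C@H](C(=C)C(=O)OC(C)(C)C)[C@H](O[Si](CC)(CC)CC)/C=C(/C)I)(c1ccccc1)c1ccccc1
F8 | step 12 | α-methylene lactone with 8-O-TES and 3-O-TBDPS | C=C1C(=O)O[C@@H](/C=C(/C)CO[Si](c2ccccc2)(c2ccccc2)C(C)(C)C)[C@H]1[C@H](O[Si](CC)(CC)CC)/C=C(/C)I
F9 | step 12 | α-methylene lactone with free 8-OH and 3-O-TBDPS | C=C1C(=O)O[C@@H](/C=C(/C)CO[Si](c2ccccc2)(c2ccccc2)C(C)(C)C)[C@H]1[C@H](O)/C=C(/C)I
F10 | step 19 | macrocyclic 3-acetoxy-1-ketone | C=C1C(=O)O[C@H]2/C=C(/C)[C@@H](OC(C)=O)CC(=O)/C(C)=C\[C@@H](OC(=O)[C@H](C)CC)[C@@H]12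
F11 | step 6 | (Z)-vinyl iodide from 5 (iodine cis to the furanose carbon) | I/C(C)=C\[C@@H]1O[C@H]2OC(C)(C)O[C@H]2[C@H]1CC(=O)OC(C)(C)C
A1 | alternative 1 | ω-formyl (Z)-2-(bromomethyl)enoate for the allylation closure | O=C/C=C(/C)[C@@H](OC(C)=O)C[C@H](O[Si](CC)(CC)CC)/C(C)=C\[C@@H](OC(=O)[C@H](C)CC)/C=C(\CBr)C(=O)OC
A2 | alternative 1 | 1-O-triethylsilyl ether of the target | C=C1C(=O)O[C@H]2/C=C(/C)[C@@H](OC(C)=O)C[C@H](O[Si](CC)(CC)CC)/C(C)=C\[C@@H](OC(=O)[C@H](C)CC)[C@@H]12
A3 | alternative 2 | diene for ring-closing metathesis at C9=C10 | C=C1C(=O)O[C@@H](/C=C(/C)[C@@H](OC(C)=O)C[C@H](O[Si](CC)(CC)CC)C(C)=C)[C@H]1[C@H](OC(=O)[C@H](C)CC)C=C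
A4 | alternative 3 | oxime diene, precursor of the nitrile oxide | C=C1C(=O)O[C@@H](/C=C(/C)C=C)[C@H]1[C@H](OC(=O)[C@H](C)CC)/C=C(/C)C=NO
A5 | alternative 3 | bridged isoxazoline (O on C3, C=N at C1) | C=C1C(=O)O[C@H]2/C=C(/C)[C@@H]3CC(=NO3)/C(C)=C\[C@@H](OC(=O)[C@H](C)CC)[C@@H]12
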